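## The problem

Target 23, 3-[(6,8-dimethoxy-2-oxo-2H-chromen-7-yl)oxy]-7-hydroxy-6,8-dimethoxy-2H-chromen-2-one, is made of two 7-oxygenated 6,8-dimethoxycoumarins: unit A keeps a free hydroxyl on C7 and carries an ether oxygen on C3, and unit B is bound to that carbon through its O7'. There is no stereocentre, so the whole difficulty is constitutional: each benzene ring is pentasubstituted. In unit A the four neighbouring oxygenated carbons C6, C7, C8 and C8a must end as methyl ether, free phenol, methyl ether and lactone oxygen, so the pattern has to be built in rather than sorted out by late selective methylation. The C3–O–C7' link is an enol ether to a phenol oxygen flanked by two methoxy groups; it is hard to make by coupling at an sp2 carbon and easy to make as an O–CH2 bond before lactone A exists. Both lactones open with hydroxide or alkoxide, the C3'=C4' double bond of unit B accepts nucleophiles and hydrogen, the electron-rich phenol is easily oxidized, and hydroxybenzyl alcohols on the way to a salicylaldehyde ionize readily to quinone methides. The feature that opens the way lies in the benzene ring of unit A: C4a (carbon-bearing), C8a (oxygen) and C7 (oxygen) alternate like the carbonyl carbons of a 3,5-dioxo ester chain, C8 and C6 lie in between and carry methoxy groups, and C5 is the only CH. The ring can therefore be folded from an open chain in which every oxygen already has its final form.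

## Retrosynthesis

**23 from 22.** No skeletal bond is cut; the C7 hydroxyl of unit A is masked in 22 as its 4-methoxybenzyl ether. A free hydroxyl would be acetylated in the lactone-forming step and would turn the earlier benzylic alcohol into a para-quinone methide precursor. A plain benzyl ether would need hydrogenolysis, which threatens C3'=C4', or a boron halide, which threatens the methyl ethers. The forward step only has to cleave an electron-rich benzyl ether with acid, which both lactones and the enol ether tolerate.

**22 from 16 and 20.** The bonds O1–C2 and C3=C4 of lactone A are cut, giving salicylaldehyde 16 and aryloxyacetic acid 20, which reacts as its mixed anhydride 21 formed in the flask. The neighbouring cut, the C3–O bond, would require coupling a 3-halocoumarin with the doubly ortho-substituted phenol 17, a poor substrate for C–O coupling. The chosen cut turns the enol ether into an ordinary alkyl aryl ether and splits the bicoumarin into a benzaldehyde and an acid built on intact isofraxidin. The forward Perkin–Oglialoro condensation must favour the aryloxyacetyl unit over the condensation of acetic anhydride itself with the aldehyde.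

**20 from 17 and 18.** The O7'–CH2 bond is cut, leading through ester 19 to isofraxidin 17 and tert-butyl bromoacetate 18. Unit B is thus bought complete, with its lactone and both methyl ethers in place. The tert-butyl ester is chosen so that the acid is released without hydroxide, which would open lactone B.

**16 from 13.** No skeletal bond is cut; the ester carbon of 13 is the future C4 and is brought to the aldehyde level through 14 and 15. The 4-hydroxyl (future C7–OH) is protected first, so that benzylic alcohol 15 has no para hydroxyl. The 2-hydroxyl stays free because it must become the lactone oxygen. The forward steps ask for selective alkylation of the non-chelated phenol, hydride reduction of a salicylate and benzylic oxidation.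

**13 from 4 and 10.** The bonds C7–C8 and C4a–C5 of unit A (C3–C4 and C1–C6 of the benzoate) are cut, giving bis(silyl enol ether) 4 and acid chloride 10 by way of 11 and 12. Substitution on a preformed polyoxygenated benzene would have to solve both regiochemistry and the differentiation of hydroxyl from methoxy. A [3+3] union of opposite polarity, with the diene terminus attacking the alkoxyvinyl carbon first, would give the 2,6-dihydroxy isomer. The chosen cut reduces a pentasubstituted arene to two acyclic pieces of four and three carbons. The forward reaction must acylate at the terminal carbon of 4 and close the ring through carbon.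

**4 from 1, and 10 from 5 and 6.** Diene 4 comes from methyl 4-methoxyacetoacetate 1 by two silylations through 2 and 3. Acid chloride 10 comes from methyl methoxyacetate 5 and methyl formate 6 by formylation to 7 and O-methylation to 8, hydrolysis to 9 and chlorination. Only ester and enolate chemistry is asked.

## Roads not taken

Alternative 1: Both pyranone double bonds, C3=C4 and C3'=C4', are cut. In the forward key step the tetraene 3-[tert-butyl(dimethyl)silyl]oxy-6-ethenyl-2,4-dimethoxyphenyl 2-[3-(acryloyloxy)-4-ethenyl-2,6-dimethoxyphenoxy]prop-2-enoate A2 would be closed twice by (H2IMes)Cl2Ru=CH(C6H4-2-OiPr) to the silyl-protected bicoumarin A1, with loss of two molecules of ethylene.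
- Merits: both lactones form in one neutral operation near the end, no hot acylating medium is needed, and the hindered ether already exists in A2 as a 2-aryloxyacrylate.
- Weak points: the closure in unit A must join a styrene to a 1,1-disubstituted, oxygen-bearing acrylate, a reluctant partner. The two closures of A2 would run at very different rates, and intermolecular metathesis of the styrenes would compete. A2 is a double aryl ester, prone to acyl transfer and hydrolysis.
- Step economy: the vinyl groups of A2 would have to come by olefination from aldehydes of the same kind as 16, which the chosen plan condenses directly, and the lactone of unit B, available ready-made in 17, would be rebuilt. The disconnection also says nothing about how the benzene rings arise.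
- Comparison: the end game leading to A1 is milder than a Perkin condensation, and that is a real advantage. The chosen plan sets against it a shorter path from the aldehyde to the bicoumarin and the use of intact isofraxidin.

Alternative 2: The benzene ring of unit B is cut at C5'–C6'. In the forward key step the cyclobutenone 4-(3,3-diethoxyprop-1-en-2-yl)-3-methoxy-4-(methoxymethoxy)-2-[(7-benzyloxy-6,8-dimethoxy-2-oxo-2H-chromen-3-yl)oxy]cyclobut-2-en-1-one A4 would undergo thermal four-electron ring opening followed at once by 6π electrocyclization and tautomerization, giving phenol A3.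
- Merits: a fully substituted arene forms with every group placed by four-membered-ring chemistry, and the ether to unit A is made early by simple vinylogous ester exchange. The future C4' arrives in A3 at the aldehyde level as an acetal, which is better than the chosen plan, where an ester must be reduced and reoxidized.
- Weak points: the route constructs the one ring that isofraxidin supplies complete, while the coumarin half of A4, with the benzene ring of unit A and an oxygen on C3, still has to be made separately. The assembly of A4 requires an alkenyl nucleophile to distinguish two similar carbonyl groups, and this decides where the ether oxygen ends up. After A3, O-methylation, two deprotections, closure of lactone B and debenzylation remain.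
- Comparison: the route is clearly longer. The chosen plan sets against the better oxidation level of A3 its cheap acyclic starting materials and the purchase of unit B.

Alternative 3: The O1–C8a bond of lactone A is cut. In the forward key step the acid 3-(4-hydroxy-3,5-dimethoxyphenyl)-2-[(6,8-dimethoxy-2-oxo-2H-chromen-7-yl)oxy]propanoic acid A6 would be oxidized at the anode to spirolactone A7, and acid would then shift the acyloxy group to the neighbouring ring carbon to give dihydrocoumarin A5.
- Merits: the symmetric syringyl ring of A6 removes any regiochemical question in the arene, the starting materials are cheap aromatic compounds, and no ring has to be built from acyclic pieces. In step count this road is shorter than the chosen one.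
- Weak points: the dienone–phenol step has two possible migrating groups. Migration of carbon instead of oxygen would give the isomer A8, and nothing in A7 enforces the oxygen shift. A5 is still two hydrogens short of the coumarin, and dehydrogenating this α-aryloxy lactone beside a free, electron-rich phenol would need protection and an oxidant that spares two electron-rich rings. The anodic step must also spare unit B.
- Comparison: the chosen plan is longer. It sets against this that every oxygen is placed by construction, that no migratory preference is relied on, and that lactone A closes directly at the coumarin oxidation level.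

Key step: step 6

Assumption: the enol ether and silyl enol ether double bonds of 2–4 and 7–12 are drawn in one geometry for definiteness; any isomer mixture would serve, because all these carbons become ring atoms of the arene. Isofraxidin (17) is taken as a purchasable natural product.

## Route

Step 1
Reactants: 1 methyl 4-methoxy-3-oxobutanoate
Product: 2 methyl (Z)-4-methoxy-3-(trimethylsilyloxy)but-2-enoate
Conditions: TMSCl, Et3N, toluene, 20 °C
Reagents that add atoms: chlorotrimethylsilane, C[Si](C)(C)Cl
Why: Soft enolization and O-silylation of a β-keto ester; the enol conjugated with the ester is the only one populated, so the silyl enol ether forms toward C2.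

Step 2
Reactants: 2 methyl (Z)-4-methoxy-3-(trimethylsilyloxy)but-2-enoate
Product: 4 (1Z,3E)-1,4-dimethoxy-1,3-bis(trimethylsilyloxy)buta-1,3-diene, via lithium dienolate 3 (not isolated)
Conditions: LiN(iPr)2, THF, −78 °C; then TMSCl, −78 to 20 °C
Reagents that add atoms: chlorotrimethylsilane, C[Si](C)(C)Cl
Why: γ-Deprotonation of the silyloxy enoate gives the extended ester enolate 3, which is silylated on oxygen; this is the standard two-stage preparation of 1,3-bis(silyl enol ethers) of acetoacetates, and 4 is used without chromatography because it is moisture-sensitive.

Step 3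
Reactants: 5 methyl 2-methoxyacetate; 6 methyl formate
Product: 8 methyl (Z)-2,3-dimethoxyprop-2-enoate, via sodium formyl ester enolate 7 (not isolated)
Conditions: NaH, THF, 0 to 20 °C; then Me2SO4, DMF, 20 °C
Reagents that add atoms: dimethyl sulfate, COS(=O)(=O)OC
Why: Crossed Claisen formylation of an ester with a non-enolizable formate, then O-methylation of the formyl ester enolate by a hard electrophile in a dipolar aprotic solvent, the usual route to β-methoxyacrylates with the β-methoxy group trans to the ester.

Step 4
Reactants: 8 methyl (Z)-2,3-dimethoxyprop-2-enoate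
Product: 9 (Z)-2,3-dimethoxyprop-2-enoic acid
Conditions: LiOH, THF/H2O, 20 °C; cold aq. HCl to pH 3 on work-up
Reagents that add atoms: lithium hydroxide, [Li+].[OH-]
Why: Saponification at the ester carbonyl; the vinylogous carbonate is a poor conjugate acceptor for hydroxide, and brief cold acidification spares the enol ether.

Step 5
Reactants: 9 (Z)-2,3-dimethoxyprop-2-enoic acid
Product: 10 (Z)-2,3-dimethoxyprop-2-enoyl chloride
Conditions: (COCl)2, DMF (cat.), CH2Cl2, 0 to 20 °C
Reagents that add atoms: oxalyl chloride, O=C(Cl)C(Cl)=O
Why: Chlorination through the chloroiminium salt under mild conditions, as used for 3-alkoxyacryloyl chlorides; the enol ether is deactivated toward HCl by conjugation with the carbonyl, and 10 is used crude after removal of volatiles.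

Step 6
Reactants: 4 (1Z,3E)-1,4-dimethoxy-1,3-bis(trimethylsilyloxy)buta-1,3-diene; 10 (Z)-2,3-dimethoxyprop-2-enoyl chloride
Product: 13 methyl 2,4-dihydroxy-3,5-dimethoxybenzoate, via silyl enol ether 11 (not isolated), via dioxo ester 12 (not isolated)
Conditions: CH2Cl2, −78 to 20 °C; evaporate; NaOMe, MeOH, 0 to 65 °C; aq. HCl on work-up
Reagents that add atoms: none
Why: The terminal carbon of 4, the most nucleophilic site of this masked acetoacetate dianion, attacks the acyl chloride of 10 in an uncatalysed Mukaiyama-type C-acylation with loss of TMSCl, forming the bond that becomes C7–C8 of unit A and leaving O3 silylated in 11, so that this oxygen cannot close while the acylation runs. Methanolysis frees dioxo ester 12, in which C2 lies between ester and ketone and C7 is the β-carbon of a vinylogous ester. Under methoxide the C2 carbanion adds to C7 in a 6-endo-trig conjugate addition, methoxide is expelled (addition–elimination), and two enolizations give the benzene ring without any oxidant; this forms the bond that becomes C4a–C5 and the carbocycle of unit A. The closest known reactions are the formal [3+3] cyclocondensations of 1,3-bis(silyl enol ethers) with 3-alkoxyenones and the aromatizing cyclization of 3,5-dioxo esters that carry a masked carbonyl at C7, made from such dienes and acid chlorides. No stereocentre is formed: the C4 centre of 12 and both enol ether geometries disappear on aromatization. Two selectivities are needed; acylation at the terminal rather than the central carbon is secured by the dienol ether itself and by the absence of a Lewis acid, which keeps the alkoxyvinyl carbon of 10 from competing with the acyl chloride. Closure through C2 rather than through the C3 enol oxygen is secured by methanolic methoxide: the oxygen closure to a 4-pyranone can be reversed by addition of methoxide at the unsubstituted ring carbon, whereas the carbon closure ends in the resorcylate dianion and cannot go back. Methoxide is also the leaving group and the ester alkoxide, so all exchange reactions are degenerate.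

Step 7
Reactants: 13 methyl 2,4-dihydroxy-3,5-dimethoxybenzoate
Product: 14 methyl 2-hydroxy-3,5-dimethoxy-4-[(4-methoxyphenyl)methoxy]benzoate
Conditions: PMBCl (1.05 equiv), K2CO3, DMF, 40 °C
Reagents that add atoms: 4-methoxybenzyl chloride, COc1ccc(CCl)cc1
Why: Williamson alkylation; the 4-hydroxyl is para to the ester and more acidic, while the 2-hydroxyl is held in a hydrogen bond to the ester carbonyl, the usual basis for mono-alkylation of 2,4-dihydroxybenzoates.

Step 8
Reactants: 14 methyl 2-hydroxy-3,5-dimethoxy-4-[(4-methoxyphenyl)methoxy]benzoate
Product: 15 6-(hydroxymethyl)-2,4-dimethoxy-3-[(4-methoxyphenyl)methoxy]phenol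
Conditions: LiAlH4, THF, 0 to 20 °C; aq. potassium sodium tartrate work-up
Reagents that add atoms: none
Why: Hydride reduction of a salicylate to the salicyl alcohol through the aluminium phenoxide; with the para oxygen alkylated only the ortho hydroxyl can assist ionization, and a neutral work-up avoids it.

Step 9
Reactants: 15 6-(hydroxymethyl)-2,4-dimethoxy-3-[(4-methoxyphenyl)methoxy]phenol
Product: 16 2-hydroxy-3,5-dimethoxy-4-[(4-methoxyphenyl)methoxy]benzaldehyde
Conditions: MnO2 (activated), CH2Cl2, 20 °C
Reagents that add atoms: none
Why: Selective benzylic oxidation of an ortho-hydroxybenzyl alcohol to the salicylaldehyde; the aldehyde is stabilized by its hydrogen bond and is not oxidized further.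

Step 10
Reactants: 17 isofraxidin (7-hydroxy-6,8-dimethoxy-2H-chromen-2-one); 18 tert-butyl 2-bromoacetate
Product: 19 tert-butyl 2-[(6,8-dimethoxy-2-oxo-2H-chromen-7-yl)oxy]acetate
Conditions: K2CO3, DMF, 50 °C
Reagents that add atoms: none
Why: Williamson alkylation of the phenoxide with an unhindered, activated primary bromide; anhydrous carbonate does not open the lactone.

Step 11
Reactants: 19 tert-butyl 2-[(6,8-dimethoxy-2-oxo-2H-chromen-7-yl)oxy]acetate
Product: 20 2-[(6,8-dimethoxy-2-oxo-2H-chromen-7-yl)oxy]acetic acid
Conditions: TFA, CH2Cl2, 20 °C
Reagents that add atoms: none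
Why: Acidolysis of the tert-butyl ester with loss of isobutene; no hydroxide is used, so lactone B stays closed.

Step 12
Reactants: 16 2-hydroxy-3,5-dimethoxy-4-[(4-methoxyphenyl)methoxy]benzaldehyde; 20 2-[(6,8-dimethoxy-2-oxo-2H-chromen-7-yl)oxy]acetic acid
Product: 22 3-[(6,8-dimethoxy-2-oxo-2H-chromen-7-yl)oxy]-6,8-dimethoxy-7-[(4-methoxyphenyl)methoxy]-2H-chromen-2-one, via mixed anhydride 21 (not isolated)
Conditions: Ac2O, Et3N, 120 °C
Reagents that add atoms: none
Why: Perkin–Oglialoro condensation: the methylene of mixed anhydride 21, acidified by the aryloxy group, condenses with the aldehyde, and acyl transfer to the ortho phenoxide with loss of acetate and water closes lactone A with the C3=C4 double bond; this is the established route from salicylaldehydes and aryloxyacetic acids to 3-aryloxycoumarins.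

Step 13
Reactants: 22 3-[(6,8-dimethoxy-2-oxo-2H-chromen-7-yl)oxy]-6,8-dimethoxy-7-[(4-methoxyphenyl)methoxy]-2H-chromen-2-one
Product: 23 3-[(6,8-dimethoxy-2-oxo-2H-chromen-7-yl)oxy]-7-hydroxy-6,8-dimethoxy-2H-chromen-2-one
Conditions: TFA, anisole, CH2Cl2, 0 to 20 °C
Reagents that add atoms: none
Why: Acidolysis of the aryl 4-methoxybenzyl ether, with anisole trapping the benzyl cation; the lactones, the methyl ethers, the enol ether and C3'=C4' are inert to these conditions.

## Compound list

1 | methyl 4-methoxy-3-oxobutanoate | COCC(=O)CC(=O)OC | starting material
2 | methyl (Z)-4-methoxy-3-(trimethylsilyloxy)but-2-enoate | COC/C(O[Si](C)(C)C)=C/C(=O)OC | intermediate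
3 | lithium (1E,3E)-1,4-dimethoxy-3-(trimethylsilyloxy)buta-1,3-dien-1-olate | [Li+].CO/C([O-])=C/C(O[Si](C)(C)C)=C\OC | intermediate (not isolated)
4 | (1Z,3E)-1,4-dimethoxy-1,3-bis(trimethylsilyloxy)buta-1,3-diene | CO/C(O[Si](C)(C)C)=C/C(O[Si](C)(C)C)=C\OC | intermediate
5 | methyl 2-methoxyacetate | COCC(=O)OC | starting material
6 | methyl formate | COC=O | starting material
7 | sodium (Z)-2,3-dimethoxy-3-oxoprop-1-en-1-olate | [Na+].[O-]/C=C(\OC)C(=O)OC | intermediate (not isolated)
8 | methyl (Z)-2,3-dimethoxyprop-2-enoate | CO/C=C(\OC)C(=O)OC | intermediate
9 | (Z)-2,3-dimethoxyprop-2-enoic acid | CO/C=C(\OC)C(=O)O | intermediate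
10 | (Z)-2,3-dimethoxyprop-2-enoyl chloride | CO/C=C(\OC)C(Cl)=O | intermediate
11 | methyl (2Z,6Z)-4,6,7-trimethoxy-5-oxo-3-(trimethylsilyloxy)hepta-2,6-dienoate (racemic at C4) | CO/C=C(\OC)C(=O)C(OC)/C(O[Si](C)(C)C)=C/C(=O)OC | intermediate (not isolated)
12 | methyl (Z)-4,6,7-trimethoxy-3,5-dioxohept-6-enoate (racemic at the enolizable C4) | CO/C=C(\OC)C(=O)C(OC)C(=O)CC(=O)OC | intermediate (not isolated)
13 | methyl 2,4-dihydroxy-3,5-dimethoxybenzoate | COC(=O)c1cc(OC)c(O)c(OC)c1O | intermediate
14 | methyl 2-hydroxy-3,5-dimethoxy-4-[(4-methoxyphenyl)methoxy]benzoate | COC(=O)c1cc(OC)c(OCc2ccc(OC)cc2)c(OC)c1O | intermediate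
15 | 6-(hydroxymethyl)-2,4-dimethoxy-3-[(4-methoxyphenyl)methoxy]phenol | OCc1cc(OC)c(OCc2ccc(OC)cc2)c(OC)c1O | intermediate
16 | 2-hydroxy-3,5-dimethoxy-4-[(4-methoxyphenyl)methoxy]benzaldehyde | O=Cc1cc(OC)c(OCc2ccc(OC)cc2)c(OC)c1O | intermediate
17 | isofraxidin (7-hydroxy-6,8-dimethoxy-2H-chromen-2-one) | COc1cc2ccc(=O)oc2c(OC)c1O | starting material
18 | tert-butyl 2-bromoacetate | CC(C)(C)OC(=O)CBr | starting material
19 | tert-butyl 2-[(6,8-dimethoxy-2-oxo-2H-chromen-7-yl)oxy]acetate | COc1cc2ccc(=O)oc2c(OC)c1OCC(=O)OC(C)(C)C | intermediate
20 | 2-[(6,8-dimethoxy-2-oxo-2H-chromen-7-yl)oxy]acetic acid | COc1cc2ccc(=O)oc2c(OC)c1OCC(=O)O | intermediate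
21 | acetic 2-[(6,8-dimethoxy-2-oxo-2H-chromen-7-yl)oxy]acetic anhydride | COc1cc2ccc(=O)oc2c(OC)c1OCC(=O)OC(C)=O | intermediate (not isolated)
22 | 3-[(6,8-dimethoxy-2-oxo-2H-chromen-7-yl)oxy]-6,8-dimethoxy-7-[(4-methoxyphenyl)methoxy]-2H-chromen-2-one | COc1cc2cc(Oc3c(OC)cc4ccc(=O)oc4c3OC)c(=O)oc2c(OC)c1OCc1ccc(OC)cc1 | intermediate
23 | 3-[(6,8-dimethoxy-2-oxo-2H-chromen-7-yl)oxy]-7-hydroxy-6,8-dimethoxy-2H-chromen-2-one | COc1cc2cc(Oc3c(OC)cc4ccc(=O)oc4c3OC)c(=O)oc2c(OC)c1O | target

## Step count and risks

Total: 13 steps. Longest linear sequence: 9 steps (steps 3, 4, 5, 6, 7, 8, 9, 12, 13, from methyl 2-methoxyacetate 5). The diene branch (steps 1–2) and the isofraxidin branch (steps 10–11) are shorter and join at steps 6 and 12.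

**Step 6 (key step).** The most likely failure is ring closure through the C3 enol oxygen of 12 instead of through C2. The diketone enolate forms first and its oxygen is well placed for a 6-endo addition–elimination at C7. If the resulting pyranone reopens too slowly under the one-pot conditions, the material is held outside the carbocyclic manifold. Fallback: the sequence sets out from 12, isolated by aqueous work-up after the acylation stage. The oxygen closure is completed on purpose with TFA in CH2Cl2 to methyl 2-(3,5-dimethoxy-4-oxo-4H-pyran-2-yl)acetate F1, which is stable and can be purified. F1 is then subjected to the pyranone-to-resorcylate ring transformation known for 2-(alkoxycarbonylmethyl)-4-pyranones, with Mg(OMe)2 in refluxing MeOH: alkoxide opens the ring at the unsubstituted carbon, and the magnesium-bound open chain recloses through the side-chain carbon. The route is rejoined at 13.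

**Step 5.** The most likely failure is loss of the enol ether by addition of HCl during chlorination, or decomposition of 10 on concentration, since it is both an acid-sensitive enol ether and a reactive acyl chloride. Fallback: the sequence sets out from 9 and 1 and avoids both the acid chloride and the silyl diene. Acid 9 is converted with carbonyldiimidazole and N,O-dimethylhydroxylamine hydrochloride into (Z)-N,2,3-trimethoxy-N-methylprop-2-enamide F2. Keto ester 1 is deprotonated twice with LiN(iPr)2 in THF at −78 °C to dilithium 1,4-dimethoxybuta-1,3-diene-1,3-bis(olate) F3, whose terminal carbon is acylated by F2 (known Claisen-type acylation of β-keto ester dianions by N-methoxy-N-methylamides). This returns to the route at 12, which is closed to 13 with NaOMe as in the second stage of step 6.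

**Step 8.** The most likely failure is ionization of the benzylic C–O bond of the aluminium alkoxide or of 15 to an ortho-quinone methide, favoured by three donor oxygens. This would lead to over-reduction to the methyl compound in the flask or to oligomerization on work-up. Fallback: the sequence sets out from 14 and never passes through the benzylic alcohol. Ester 14 is converted with N,O-dimethylhydroxylamine hydrochloride and iPrMgCl (excess, THF, −10 to 20 °C) into 2-hydroxy-N,3,5-trimethoxy-4-[(4-methoxyphenyl)methoxy]-N-methylbenzamide F4. F4 is reduced with LiAlH4 at −20 °C to the chelated hemiaminal, which gives the aldehyde on hydrolysis. The route is rejoined at 16, and step 9 is no longer needed.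

**Step 12.** The most likely failure is the competing Perkin reaction of acetic anhydride itself, which would give the 3-unsubstituted coumarin, or stalling at the O-acetylated aldehyde. The aldehyde of 16 is deactivated by three donor oxygens and the methylene of 21 is only weakly acidic. Fallback: the sequence sets out from 16 and 20 and uses no acetate. The phenol of 16 is esterified with 20 (EDC hydrochloride, DMAP, CH2Cl2) to 2-formyl-4,6-dimethoxy-5-[(4-methoxyphenyl)methoxy]phenyl 2-[(6,8-dimethoxy-2-oxo-2H-chromen-7-yl)oxy]acetate F5. F5 is closed by intramolecular Knoevenagel-type aldol condensation with DBU in MeCN at 60 °C, the known two-stage route to 3-substituted coumarins. The route is rejoined at 22.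

## Further compounds

F1 | step 6 | methyl 2-(3,5-dimethoxy-4-oxo-4H-pyran-2-yl)acetate | COC(=O)Cc1occ(OC)c(=O)c1OC
F2 | step 5 | (Z)-N,2,3-trimethoxy-N-methylprop-2-enamide | CO/C=C(\OC)C(=O)N(C)OC
F3 | step 5 | dilithium 1,4-dimethoxybuta-1,3-diene-1,3-bis(olate) (dianion of 1, geometry not fixed) | [Li+].[Li+].COC=C([O-])C=C([O-])OC
F4 | step 8 | 2-hydroxy-N,3,5-trimethoxy-4-[(4-methoxyphenyl)methoxy]-N-methylbenzamide | CON(C)C(=O)c1cc(OC)c(OCc2ccc(OC)cc2)c(OC)c1O
F5 | step 12 | 2-formyl-4,6-dimethoxy-5-[(4-methoxyphenyl)methoxy]phenyl 2-[(6,8-dimethoxy-2-oxo-2H-chromen-7-yl)oxy]acetate | O=Cc1cc(OC)c(OCc2ccc(OC)cc2)c(OC)c1OC(=O)COc1c(OC)cc2ccc(=O)oc2c1OC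
A1 | alternative 1 | 7-[tert-butyl(dimethyl)silyl]oxy-3-[(6,8-dimethoxy-2-oxo-2H-chromen-7-yl)oxy]-6,8-dimethoxy-2H-chromen-2-one | COc1cc2cc(Oc3c(OC)cc4ccc(=O)oc4c3OC)c(=O)oc2c(OC)c1O[Si](C)(C)C(C)(C)C
A2 | alternative 1 | 3-[tert-butyl(dimethyl)silyl]oxy-6-ethenyl-2,4-dimethoxyphenyl 2-[3-(acryloyloxy)-4-ethenyl-2,6-dimethoxyphenoxy]prop-2-enoate | C=CC(=O)Oc1c(C=C)cc(OC)c(OC(=C)C(=O)Oc2c(C=C)cc(OC)c(O[Si](C)(C)C(C)(C)C)c2OC)c1OC
A3 | alternative 2 | 2-[(7-benzyloxy-6,8-dimethoxy-2-oxo-2H-chromen-3-yl)oxy]-5-(diethoxymethyl)-3-methoxy-4-(methoxymethoxy)phenol | Oc1cc(C(OCC)OCC)c(OCOC)c(OC)c1Oc1cc2cc(OC)c(OCc3ccccc3)c(OC)c2oc1=O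
A4 | alternative 2 | 4-(3,3-diethoxyprop-1-en-2-yl)-3-methoxy-4-(methoxymethoxy)-2-[(7-benzyloxy-6,8-dimethoxy-2-oxo-2H-chromen-3-yl)oxy]cyclobut-2-en-1-one (racemic) | O=C1C(Oc2cc3cc(OC)c(OCc4ccccc4)c(OC)c3oc2=O)=C(OC)C1(OCOC)C(=C)C(OCC)OCC
A5 | alternative 3 | 3-[(6,8-dimethoxy-2-oxo-2H-chromen-7-yl)oxy]-7-hydroxy-6,8-dimethoxy-3,4-dihydro-2H-chromen-2-one (racemic) | COc1cc2CC(Oc3c(OC)cc4ccc(=O)oc4c3OC)C(=O)Oc2c(OC)c1O
A6 | alternative 3 | 3-(4-hydroxy-3,5-dimethoxyphenyl)-2-[(6,8-dimethoxy-2-oxo-2H-chromen-7-yl)oxy]propanoic acid (racemic) | COc1cc(CC(Oc2c(OC)cc3ccc(=O)oc3c2OC)C(=O)O)cc(OC)c1O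
A7 | alternative 3 | 3-[(6,8-dimethoxy-2-oxo-2H-chromen-7-yl)oxy]-7,9-dimethoxy-1-oxaspiro[4.5]deca-6,9-diene-2,8-dione (racemic) | COC1=CC2(CC(Oc3c(OC)cc4ccc(=O)oc4c3OC)C(=O)O2)C=C(OC)C1=O
A8 | alternative 3 | 3-[(6,8-dimethoxy-2-oxo-2H-chromen-7-yl)oxy]-6-hydroxy-5,7-dimethoxy-3,4-dihydro-2H-chromen-2-one (racemic) | COc1cc2OC(=O)C(Oc3c(OC)cc4ccc(=O)oc4c3OC)Cc2c(OC)c1O
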